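**Plan**

1. Atom labels (kept for all intermediates; they differ from name locants): C1 (CHOAc), C2 (CH2), C3 (CHBr), C4 (CMe2), C5 (CHCl), C6 (ring carbon of the alkylidene), C7 (=CH), C8 (CH2Br). The C1 acetate and C8 bromide are the 1,4-ends of an allylic system, so they are removed first back to a C1–C6 vinyl epoxide and then to the diene C1=C6–C7=C8.
2. C6 carries both ring bonds (to C1 and C5) and the two-carbon side chain, so this 1-vinylcyclohexene is an enyne-metathesis product. Cutting C1=C6 and C7=C8 gives a 1,7-enyne with a terminal alkene at C1 and the alkyne C6≡C7.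
3. The enyne is cut at C6≡C7 (C7 from a diazophosphonate), C5–Cl (aldehyde α-chlorination), C3–Br (from C3–B) and C3–C4 (lithiation–borylation of a but-3-enyl benzoate with the C4–C6 tertiary boronic ester from conjugate borylation).
4. Forward: the chain is joined at C3–C4, bromine and chlorine are installed, the alkyne is added, the only ring closes by enyne metathesis, and epoxidation, SN2′ hydrobromination and acetylation finish the route.
5. Stereochemistry: C3 from (+)-sparteine-directed lithiation followed by stereoinvertive bromodeboronation; C5 from imidazolidinone-catalysed chlorination; C1 from epoxidation anti to the C5 chloride; the C6=C7 geometry from SN2′ opening through the s-trans vinyl epoxide.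

Key step: step 10

Assumption: the target is read as (1S,3R,5R) with a Z side-chain alkene (OAc and Br cis on the ring, Cl trans to both); (+)-sparteine and 2,4,6-triisopropylbenzoyl chloride are taken as commercial reagents.

**Step 1**
Reactants: 1 bis(pinacolato)diboron; 2 methyl 3-methylbut-2-enoate
Product: 3 methyl 3-methyl-3-(4,4,5,5-tetramethyl-1,3,2-dioxaborolan-2-yl)butanoate
Conditions: CuCl (5 mol%), Xantphos (5 mol%), NaOtBu (10 mol%), MeOH (2 equiv), THF, rt
Reagents that add atoms: none
Why: Copper-catalysed conjugate borylation of a β,β-disubstituted enoate, in which the copper–boryl species adds 1,4 and methanol protonates the copper enolate, gives the tertiary boronic ester without creating a stereocentre.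

**Step 2**
Reactants: 3 methyl 3-methyl-3-(4,4,5,5-tetramethyl-1,3,2-dioxaborolan-2-yl)butanoate
Product: 4 3-methyl-3-(4,4,5,5-tetramethyl-1,3,2-dioxaborolan-2-yl)butanal
Conditions: i-Bu2AlH (1.1 equiv), CH2Cl2, −78 °C; aq. KNaC4H4O6 work-up
Reagents that add atoms: none
Why: Partial hydride reduction of the ester at low temperature should stop at the aldehyde because the tetrahedral aluminium hemiacetal survives until work-up, and the hindered tertiary boronic ester is not attacked.

**Step 3**
Reactants: 4 3-methyl-3-(4,4,5,5-tetramethyl-1,3,2-dioxaborolan-2-yl)butanal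
Product: 5 2-(4,4-dimethoxy-2-methylbutan-2-yl)-4,4,5,5-tetramethyl-1,3,2-dioxaborolane
Conditions: HC(OMe)3, MeOH, p-TsOH·H2O (cat.), rt
Reagents that add atoms: trimethyl orthoformate, COC(OC)OC; methanol, CO
Why: Acid-catalysed acetalisation with the orthoformate as water scavenger masks the aldehyde as a dimethyl acetal that tolerates the organolithium reagents of steps 5 and 6.

**Step 4**
Reactants: 6 but-3-en-1-ol
Product: 7 but-3-en-1-yl 2,4,6-triisopropylbenzoate
Conditions: 2,4,6-triisopropylbenzoyl chloride, Et3N, DMAP (cat.), CH2Cl2, rt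
Reagents that add atoms: 2,4,6-triisopropylbenzoyl chloride, CC(C)c1cc(C(C)C)c(C(=O)Cl)c(C(C)C)c1
Why: Acylation of the primary alcohol gives the hindered benzoate, whose carbonyl directs α-lithiation and whose carboxylate is a good leaving group for the later 1,2-shift.

**Step 5**
Reactants: 7 but-3-en-1-yl 2,4,6-triisopropylbenzoate; 5 2-(4,4-dimethoxy-2-methylbutan-2-yl)-4,4,5,5-tetramethyl-1,3,2-dioxaborolane
Product: 10 (S)-2-(7,7-dimethoxy-5,5-dimethylhept-1-en-4-yl)-4,4,5,5-tetramethyl-1,3,2-dioxaborolane, via lithiated benzoate 8 (not isolated), via boronate complex 9 (not isolated)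
Conditions: s-BuLi (1.3 equiv), (+)-sparteine (1.3 equiv), Et2O, −78 °C; then 5, −78 °C; then 35 °C
Reagents that add atoms: none
Why: In this lithiation–borylation, (+)-sparteine-mediated deprotonation removes the pro-R hydrogen to give the configurationally stable (R)-organolithium 8, which adds to boron of 5 with retention, and the tertiary alkyl group then migrates from boron to carbon anti to the departing benzoate (inversion), forming the C3–C4 bond and setting C3 as the (S)-boronic ester.

**Step 6**
Reactants: 10 (S)-2-(7,7-dimethoxy-5,5-dimethylhept-1-en-4-yl)-4,4,5,5-tetramethyl-1,3,2-dioxaborolane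
Product: 12 (R)-4-bromo-7,7-dimethoxy-5,5-dimethylhept-1-ene, via aryl boronate complex 11 (not isolated)
Conditions: 3,5-(CF3)2C6H3Br, n-BuLi, THF, −78 °C; then 10, −78 °C; then NBS, −78 °C → rt
Reagents that add atoms: N-bromosuccinimide, O=C1CCC(=O)N1Br
Why: In this stereoinvertive bromodeboronation the electron-poor aryllithium turns the secondary boronic ester into a carbon-nucleophilic boronate complex, and NBS attacks the C–B bond from the rear (SE2 with inversion), so the (S)-boronate should give the (R)-bromide without touching the alkene or the acetal.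

**Step 7**
Reactants: 12 (R)-4-bromo-7,7-dimethoxy-5,5-dimethylhept-1-ene
Product: 13 (R)-4-bromo-3,3-dimethylhept-6-enal
Conditions: TFA/H2O (1:1), CHCl3, 0 °C
Reagents that add atoms: water, O
Why: Mild aqueous acid hydrolysis of the dimethyl acetal releases the aldehyde, while the neopentyl-type secondary bromide and the alkene are inert to these conditions.

**Step 8**
Reactants: 13 (R)-4-bromo-3,3-dimethylhept-6-enal
Product: 14 (2S,4R)-4-bromo-2-chloro-3,3-dimethylhept-6-enal
Conditions: (5S)-5-benzyl-2,2,3-trimethylimidazolidin-4-one·TFA (20 mol%), 2,3,4,5,6,6-hexachlorocyclohexa-2,4-dien-1-one (1.2 equiv), acetone, −30 °C; used crude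
Reagents that add atoms: 2,3,4,5,6,6-hexachlorocyclohexa-2,4-dien-1-one, O=C1C(Cl)=C(Cl)C(Cl)=C(Cl)C1(Cl)Cl
Why: In this enamine-catalysed asymmetric α-chlorination the E-enamine is chlorinated on its Si face, opposite the benzyl group of the (5S) catalyst, which sets C5 as the (2S) chloride under catalyst control, the remote C3 centre beyond the quaternary carbon having little influence.

**Step 9**
Reactants: 14 (2S,4R)-4-bromo-2-chloro-3,3-dimethylhept-6-enal
Product: 15 (3R,5R)-5-bromo-3-chloro-4,4-dimethyloct-7-en-1-yne
Conditions: dimethyl (1-diazo-2-oxopropyl)phosphonate, K2CO3, MeOH, 0 °C → rt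
Reagents that add atoms: dimethyl (1-diazo-2-oxopropyl)phosphonate, COP(=O)(OC)C(=[N+]=[N-])C(C)=O
Why: In this Seyferth–Gilbert homologation with the Ohira–Bestmann reagent the diazophosphonate anion undergoes Horner–Wadsworth–Emmons addition–elimination with the aldehyde and the diazoalkene loses N2 with 1,2-hydrogen shift to the terminal alkyne, and the mild base together with the hindered α-position should preserve the C5 configuration.

**Step 10**
Reactants: 15 (3R,5R)-5-bromo-3-chloro-4,4-dimethyloct-7-en-1-yne
Product: 16 (4R,6R)-4-bromo-6-chloro-5,5-dimethyl-1-vinylcyclohex-1-ene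
Conditions: second-generation Grubbs catalyst RuCl2(=CHPh)(H2IMes)(PCy3) (5 mol%), ethylene (1 atm), toluene (0.02 M), 60 °C
Reagents that add atoms: ethylene, C=C
Why: The ruthenium methylidene kept alive by ethylene exchanges with the monosubstituted alkene to give an alkylidene at C1, which adds [2+2] across the C6≡C7 triple bond; the ruthenacyclobutene opens to the C1=C6 ring alkene and a vinylcarbene at C7 that ethylene caps as the C7=C8 methylene. The closest known reaction is ring-closing enyne metathesis of 1,7-enynes to 1-vinylcyclohexenes under an ethylene atmosphere. The six-membered ring closes in the exo mode, C1 bonding to the internal alkyne carbon C6. No stereocentre is formed, and C3 and C5 are untouched because neither belongs to the reacting π systems. The step needs exo closure rather than endo closure to a seven-membered diene or alkyne oligomerisation: the C4 gem-dimethyl group favours cyclisation (Thorpe–Ingold effect), the terminal alkene initiates faster than the hindered propargylic alkyne, and ethylene suppresses oligomerisation, while even yne-first cross-metathesis with ethylene would give a triene that ring-closes to the same diene.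

**Step 11**
Reactants: 16 (4R,6R)-4-bromo-6-chloro-5,5-dimethyl-1-vinylcyclohex-1-ene
Product: 17 (1S,2S,4R,6S)-4-bromo-2-chloro-3,3-dimethyl-1-vinyl-7-oxabicyclo[4.1.0]heptane
Conditions: m-CPBA (1.05 equiv), NaHCO3, CH2Cl2, −20 → 0 °C
Reagents that add atoms: 3-chloroperoxybenzoic acid, OOC(=O)c1cccc(Cl)c1
Why: Prilezhaev epoxidation should take the trisubstituted ring alkene in preference to the vinyl group, and the peracid should approach the face opposite the C5–Cl bond, which A(1,2) strain with the vinyl group holds pseudoaxial and which repels the reagent sterically and by its dipole, setting C1 and C6.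

**Step 12**
Reactants: 17 (1S,2S,4R,6S)-4-bromo-2-chloro-3,3-dimethyl-1-vinyl-7-oxabicyclo[4.1.0]heptane
Product: 18 (1S,3R,5R)-5-bromo-2-[(Z)-2-bromoethylidene]-3-chloro-4,4-dimethylcyclohexan-1-ol
Conditions: 48% aq. HBr (1.1 equiv), CuBr (5 mol%), Et2O, −20 °C
Reagents that add atoms: hydrogen bromide, Br
Why: In this conjugate (SN2′) hydrobromination of a vinyl oxirane, bromide attacks the unhindered C8 terminus as the protonated C6–O bond breaks, direct attack at the fully substituted C6 being blocked by the C5 chloride, and reaction through the s-trans vinyl epoxide places C8 cis to C5, a geometry also favoured by A(1,3) strain with the equatorial C1 hydroxyl, while C1 keeps its configuration.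

**Step 13**
Reactants: 18 (1S,3R,5R)-5-bromo-2-[(Z)-2-bromoethylidene]-3-chloro-4,4-dimethylcyclohexan-1-ol
Product: 19 (1S,3R,5R)-5-bromo-2-[(Z)-2-bromoethylidene]-3-chloro-4,4-dimethylcyclohexyl acetate
Conditions: Ac2O (1.5 equiv), Sc(OTf)3 (1 mol%), MeCN, −20 °C
Reagents that add atoms: acetic anhydride, CC(=O)OC(C)=O
Why: Lewis acid-catalysed acetylation of the secondary allylic alcohol avoids nucleophilic amine bases that would quaternise at the primary allylic bromide, and C1 is not touched.

**Compound list**

1 | bis(pinacolato)diboron | CC1(C)OB(OC1(C)C)B1OC(C)(C)C(C)(C)O1 | starting material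
2 | methyl 3-methylbut-2-enoate | COC(=O)C=C(C)C | starting material
3 | methyl 3-methyl-3-(4,4,5,5-tetramethyl-1,3,2-dioxaborolan-2-yl)butanoate | COC(=O)CC(C)(C)B1OC(C)(C)C(C)(C)O1 | intermediate
4 | 3-methyl-3-(4,4,5,5-tetramethyl-1,3,2-dioxaborolan-2-yl)butanal | O=CCC(C)(C)B1OC(C)(C)C(C)(C)O1 | intermediate
5 | 2-(4,4-dimethoxy-2-methylbutan-2-yl)-4,4,5,5-tetramethyl-1,3,2-dioxaborolane | COC(OC)CC(C)(C)B1OC(C)(C)C(C)(C)O1 | intermediate
6 | but-3-en-1-ol | C=CCCO | starting material
7 | but-3-en-1-yl 2,4,6-triisopropylbenzoate | C=CCCOC(=O)c1c(C(C)C)cc(C(C)C)cc1C(C)C | intermediate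
8 | (R)-1-lithiobut-3-en-1-yl 2,4,6-triisopropylbenzoate, (+)-sparteine complex (not isolated) | C=CC[C@@H]([Li])OC(=O)c1c(C(C)C)cc(C(C)C)cc1C(C)C | intermediate
9 | lithium boronate complex of 8 and 5 (not isolated) | C=CC[C@H](OC(=O)c1c(C(C)C)cc(C(C)C)cc1C(C)C)[B-]1(OC(C)(C)C(C)(C)O1)C(C)(C)CC(OC)OC.[Li+] | intermediate
10 | (S)-2-(7,7-dimethoxy-5,5-dimethylhept-1-en-4-yl)-4,4,5,5-tetramethyl-1,3,2-dioxaborolane | C=CC[C@H](B1OC(C)(C)C(C)(C)O1)C(C)(C)CC(OC)OC | intermediate
11 | lithium [3,5-bis(trifluoromethyl)phenyl] boronate complex of 10 (not isolated) | C=CC[C@H]([B-]1(OC(C)(C)C(C)(C)O1)c1cc(C(F)(F)F)cc(C(F)(F)F)c1)C(C)(C)CC(OC)OC.[Li+] | intermediate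
12 | (R)-4-bromo-7,7-dimethoxy-5,5-dimethylhept-1-ene | C=CC[C@@H](Br)C(C)(C)CC(OC)OC | intermediate
13 | (R)-4-bromo-3,3-dimethylhept-6-enal | C=CC[C@@H](Br)C(C)(C)CC=O | intermediate
14 | (2S,4R)-4-bromo-2-chloro-3,3-dimethylhept-6-enal | C=CC[C@@H](Br)C(C)(C)[C@H](Cl)C=O | intermediate
15 | (3R,5R)-5-bromo-3-chloro-4,4-dimethyloct-7-en-1-yne | C=CC[C@@H](Br)C(C)(C)[C@H](Cl)C#C | intermediate
16 | (4R,6R)-4-bromo-6-chloro-5,5-dimethyl-1-vinylcyclohex-1-ene | C=CC1=CC[C@@H](Br)C(C)(C)[C@@H]1Cl | intermediate
17 | (1S,2S,4R,6S)-4-bromo-2-chloro-3,3-dimethyl-1-vinyl-7-oxabicyclo[4.1.0]heptane | C=C[C@]12O[C@H]1C[C@@H](Br)C(C)(C)[C@@H]2Cl | intermediate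
18 | (1S,3R,5R)-5-bromo-2-[(Z)-2-bromoethylidene]-3-chloro-4,4-dimethylcyclohexan-1-ol | O[C@H]1C[C@@H](Br)C(C)(C)[C@H](Cl)/C1=C\CBr | intermediate
19 | (1S,3R,5R)-5-bromo-2-[(Z)-2-bromoethylidene]-3-chloro-4,4-dimethylcyclohexyl acetate | CC(=O)O[C@H]1C[C@@H](Br)C(C)(C)[C@H](Cl)/C1=C\CBr | target

**Step count and risks**

Total steps: 13. Longest linear sequence: 12 steps (steps 1–3 and 5–13); step 4 is a one-step branch.

Steps most likely to fail:

Step 11. The peracid may attack the wrong face or show poor facial selectivity, because the axial C4 methyl group sits on the face anti to chlorine and competes with the shielding by the C5 chloride; over-oxidation at the vinyl group is a lesser concern. Fallback: starting from diene 16, accept attack syn to chlorine, which would give the diastereomeric epoxide (1R,2S,4R,6R)-4-bromo-2-chloro-3,3-dimethyl-1-vinyl-7-oxabicyclo[4.1.0]heptane F1. The same SN2′ hydrobromination (aq. HBr, CuBr, Et2O, −20 °C) would give the C1-epimeric allylic alcohol (1R,3R,5R)-5-bromo-2-[(Z)-2-bromoethylidene]-3-chloro-4,4-dimethylcyclohexan-1-ol F2; here the alkene geometry rests on the kinetic s-trans preference alone. A Mitsunobu reaction with acetic acid (PPh3, DIAD, THF, 0 °C) would then invert C1 and return to the route at target 19, so that both epoxide diastereomers converge.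

Step 6. Stereochemical fidelity may be lost through single-electron oxidation of the hindered boronate complex, or rear-side attack next to the quaternary C4 may be too slow and give way to protodeboronation. Fallback: starting from boronic ester 10, oxidise the C–B bond with retention (NaOH, H2O2, THF/H2O, 0 °C) to the alcohol (S)-7,7-dimethoxy-5,5-dimethylhept-1-en-4-ol F3. Invertive deoxybromination of this hindered secondary alcohol ((n-C8H17)3P, CBr4, toluene, 70 °C) comes back at bromide 12. Both the main step and this detour invert C3, so the same enantiomer of 10 serves.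

Step 9. The α-chloro aldehyde may epimerise at C5 by enolisation, or add methanol, under the basic methanolic conditions before homologation takes place. Fallback: starting from aldehyde 14, a base-free Ramirez dibromo-olefination (CBr4, PPh3, CH2Cl2, 0 °C) would give (3R,5R)-1,1,5-tribromo-3-chloro-4,4-dimethylocta-1,7-diene F4. Bromine–lithium exchange with Fritsch–Buttenberg–Wiechell rearrangement (n-BuLi, 2.1 equiv, THF, −100 °C, cold quench with AcOH; Corey–Fuchs sequence) comes back at enyne 15.

Further compounds
F1 | step 11 | (1R,2S,4R,6R)-4-bromo-2-chloro-3,3-dimethyl-1-vinyl-7-oxabicyclo[4.1.0]heptane | C=C[C@@]12O[C@@H]1C[C@@H](Br)C(C)(C)[C@@H]2Cl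
F2 | step 11 | (1R,3R,5R)-5-bromo-2-[(Z)-2-bromoethylidene]-3-chloro-4,4-dimethylcyclohexan-1-ol | O[C@@H]1C[C@@H](Br)C(C)(C)[C@H](Cl)/C1=C\CBr
F3 | step 6 | (S)-7,7-dimethoxy-5,5-dimethylhept-1-en-4-ol | C=CC[C@H](O)C(C)(C)CC(OC)OC
F4 | step 9 | (3R,5R)-1,1,5-tribromo-3-chloro-4,4-dimethylocta-1,7-diene | C=CC[C@@H](Br)C(C)(C)[C@H](Cl)C=C(Br)Br
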